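**Plan**

- Retrosynthetic cuts (benzo[7]annulene numbering: C5 spiro carbon, C6 ring CH2, C7 and C8 the methyl-bearing carbons, C9 the benzylic carbinol carbon): the C9–O ester bond (with inversion), the C7–H bond (back to an exocyclic methylene), the C8–C9 ring bond, the bond from the arm's alkene carbon to CH2B, the C5–C6 bond and the biaryl bond.
- Enabling feature: in the seven-membered ring, carbinol carbon C9 is bonded to methyl-bearing C8, and C7 next to it carries a one-carbon branch. With that branch as =CH2, the unit C9(OH)–C8(CH3)–C7(=CH2) is a homoallylic alcohol, the imprint of a crotyl-type addition of a 2-substituted allyl metal to an aryl aldehyde.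
- Forward order: Suzuki coupling joins rings A and B; Birch reductive alkylation dearomatises ring B and creates quaternary C5 with the four-carbon arm; oxidation gives the cross-conjugated dienone and the aldehyde; the arm's bromoalkene becomes the allylboronate; the seven-membered ring closes last.
- Stereochemistry: the arm's alkene geometry is fixed in (Z)-2-bromobut-2-enal and carried unchanged into the E allylboronate, which through the chair gives C8/C9 cis. A chiral phosphoric acid chooses the enantiomer, hydroxyl-directed hydrogenation sets C7, and Mitsunobu benzoylation inverts C9.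

Key step: step 11

Assumption: (R)-TRIP, the (R)-3,3'-bis(2,4,6-triisopropylphenyl)-1,1'-binaphthyl-2,2'-diyl hydrogen phosphate, is taken to select the same chair handedness as in intermolecular allylborations, with aryl and hydrogen exchanged at the carbonyl carbon; should the (8R,9R) alcohol form instead, the (S)-acid is used.

**Route**

Step 1
Reactants: 1 2-bromo-3,4,5-trimethoxybenzaldehyde; 2 3,5-dimethoxyphenylboronic acid
Product: 3 2-(3,5-dimethoxyphenyl)-3,4,5-trimethoxybenzaldehyde
Conditions: Pd(OAc)2 (2 mol%), SPhos (4 mol%), K3PO4, toluene/H2O, 90 °C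
Reagents that add atoms: none
Why: Suzuki–Miyaura coupling of a doubly ortho-substituted aryl bromide is routine with a dialkylbiarylphosphine ligand, the formyl group speeding oxidative addition and the boronic acid carrying no ortho substituent.

Step 2
Reactants: 3 2-(3,5-dimethoxyphenyl)-3,4,5-trimethoxybenzaldehyde
Product: 4 [2-(3,5-dimethoxyphenyl)-3,4,5-trimethoxyphenyl]methanol
Conditions: NaBH4, MeOH/THF, 0 °C
Reagents that add atoms: none
Why: Hydride reduction of the aryl aldehyde gives the benzylic alcohol, whose lithium alkoxide is the one form of the formyl carbon that withstands the dissolving-metal step that follows.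

Step 3
Reactants: 5 (E)-but-2-enal
Product: 7 (Z)-2-bromobut-2-enal, via 2,3-dibromobutanal 6 (not isolated)
Conditions: Br2, CH2Cl2, 0 °C; then Et3N, 0 °C to rt
Reagents that add atoms: bromine, BrBr
Why: Bromine addition to the enal followed by amine-induced dehydrobromination (loss of the acidic alpha hydrogen and the beta bromide) is the standard way to 2-bromo enals and should give the more stable isomer, with bromine cis to methyl and formyl trans to it.

Step 4
Reactants: 7 (Z)-2-bromobut-2-enal
Product: 8 (Z)-2-bromobut-2-en-1-ol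
Conditions: NaBH4, CeCl3·7H2O, MeOH, 0 °C
Reagents that add atoms: none
Why: Luche reduction delivers hydride to the carbonyl carbon only and leaves the bromoalkene and its geometry untouched.

Step 5
Reactants: 8 (Z)-2-bromobut-2-en-1-ol
Product: 9 (Z)-1,2-dibromobut-2-ene
Conditions: PBr3, Et2O, 0 °C
Reagents that add atoms: phosphorus tribromide, BrP(Br)Br
Why: Bromination of the primary allylic alcohol through its phosphite ester (SN2 displacement by bromide) keeps the trisubstituted alkene geometry and gives the primary allylic bromide.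

Step 6
Reactants: 4 [2-(3,5-dimethoxyphenyl)-3,4,5-trimethoxyphenyl]methanol; 9 (Z)-1,2-dibromobut-2-ene
Product: 11 {2-[1-((Z)-2-bromobut-2-en-1-yl)-3,5-dimethoxycyclohexa-2,5-dien-1-yl]-3,4,5-trimethoxyphenyl}methanol, via dilithium alkoxide cyclohexadienide 10 (not isolated)
Conditions: Li (2.5 equiv), NH3/THF, −78 °C; isoprene; then 9, −78 °C; NH4Cl
Reagents that add atoms: none
Why: Birch reductive alkylation of a biaryl, in which the 3,5-dimethoxyphenyl ring takes up two electrons and one proton at the carbon between the methoxy groups, the remaining ring-junction cyclohexadienyl anion is stabilised by ring A and is alkylated there by the primary allylic bromide in an SN2 step that keeps the bromoalkene geometry, and the benzylic oxygen survives as its lithium alkoxide.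

Step 7
Reactants: 11 {2-[1-((Z)-2-bromobut-2-en-1-yl)-3,5-dimethoxycyclohexa-2,5-dien-1-yl]-3,4,5-trimethoxyphenyl}methanol
Product: 12 2-[1-((Z)-2-bromobut-2-en-1-yl)-3,5-dimethoxy-4-oxocyclohexa-2,5-dien-1-yl]-3,4,5-trimethoxybenzaldehyde
Conditions: (C5H5NH)2Cr2O7 (excess), t-BuOOH, Celite, benzene, 0 °C to rt
Reagents that add atoms: tert-butyl hydroperoxide, CC(C)(C)OO
Why: Oxidation of the doubly allylic methylene of a Birch-derived cyclohexa-1,4-diene with hexavalent chromium and tert-butyl hydroperoxide is an established route to 4,4-disubstituted cyclohexa-2,5-dienones that tolerates enol ethers, the peroxyl radical being trapped at the ring carbon remote from the quaternary centre, while the same oxidant takes the benzylic alcohol to the aldehyde.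

Step 8
Reactants: 12 2-[1-((Z)-2-bromobut-2-en-1-yl)-3,5-dimethoxy-4-oxocyclohexa-2,5-dien-1-yl]-3,4,5-trimethoxybenzaldehyde
Product: 13 4-((Z)-2-bromobut-2-en-1-yl)-4-[6-(dimethoxymethyl)-2,3,4-trimethoxyphenyl]-2,6-dimethoxycyclohexa-2,5-dien-1-one
Conditions: HC(OMe)3, PPTS (5 mol%), MeOH, rt
Reagents that add atoms: trimethyl orthoformate, COC(OC)OC; methanol, CO
Why: Acetalisation with an orthoester under weak pyridinium acid masks the aldehyde for the basic coupling step and is too mild to trigger the dienone–phenol rearrangement of the 4,4-disubstituted dienone.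

Step 9
Reactants: 13 4-((Z)-2-bromobut-2-en-1-yl)-4-[6-(dimethoxymethyl)-2,3,4-trimethoxyphenyl]-2,6-dimethoxycyclohexa-2,5-dien-1-one; 14 bis(4,4,5,5-tetramethyl-1,3,2-dioxaborolan-2-yl)methane
Product: 15 4-[6-(dimethoxymethyl)-2,3,4-trimethoxyphenyl]-2,6-dimethoxy-4-{(E)-2-[(4,4,5,5-tetramethyl-1,3,2-dioxaborolan-2-yl)methyl]but-2-en-1-yl}cyclohexa-2,5-dien-1-one
Conditions: Pd(P(t-Bu)3)2 (5 mol%), KOH (aq), 1,4-dioxane, rt
Reagents that add atoms: none
Why: Suzuki–Miyaura coupling of a geminal bis(boronate) with an alkenyl bromide, in which hydroxide activates one boron for transmetalation while the second stays on carbon, forms the alkenyl–CH2B bond with retention of alkene geometry (CH2B cis to methyl) and leaves acetal and dienone alone.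

Step 10
Reactants: 15 4-[6-(dimethoxymethyl)-2,3,4-trimethoxyphenyl]-2,6-dimethoxy-4-{(E)-2-[(4,4,5,5-tetramethyl-1,3,2-dioxaborolan-2-yl)methyl]but-2-en-1-yl}cyclohexa-2,5-dien-1-one
Product: 16 2-(3,5-dimethoxy-4-oxo-1-{(E)-2-[(4,4,5,5-tetramethyl-1,3,2-dioxaborolan-2-yl)methyl]but-2-en-1-yl}cyclohexa-2,5-dien-1-yl)-3,4,5-trimethoxybenzaldehyde
Conditions: oxalic acid on wet SiO2, CH2Cl2, 0 °C; cold filtration, used at once
Reagents that add atoms: water, O
Why: Acetal hydrolysis of the dimethyl acetal of an electron-rich aryl aldehyde proceeds on weakly acidic wet silica at 0 °C, conditions under which the pinacol boronate and the dienone persist and the uncatalysed ring closure is expected to be slow.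

Step 11
Reactants: 16 2-(3,5-dimethoxy-4-oxo-1-{(E)-2-[(4,4,5,5-tetramethyl-1,3,2-dioxaborolan-2-yl)methyl]but-2-en-1-yl}cyclohexa-2,5-dien-1-yl)-3,4,5-trimethoxybenzaldehyde
Product: 18 (8S,9S)-9-hydroxy-2,3,3',4,5'-pentamethoxy-8-methyl-7-methylidene-6,7,8,9-tetrahydrospiro[benzo[7]annulene-5,1'-cyclohexa[2,5]dien]-4'-one (hydroxyl cis to the C8 methyl), via O-pinacolboryl ether 17 (not isolated)
Conditions: (R)-TRIP (10 mol%), 4 Å MS, toluene, −30 °C; then aq NaHCO3
Reagents that add atoms: none
Why: The phosphoric acid hydrogen-bonds to a dioxaborolane oxygen and raises the Lewis acidity of boron, the aldehyde oxygen binds boron, and the gamma carbon (CH–CH3) of the allyl unit adds to the carbonyl carbon through a closed six-membered chair with allyl transposition, leaving the exocyclic methylene and an O-boryl ether that is hydrolysed on work-up. The closest known reaction type is the phosphoric-acid-catalysed allyl- and crotylboration of aryl aldehydes with pinacol boronates, used here in its ring-closing form, whose thermal version is well established for boronates tethered to aldehydes. The seven-membered carbocycle closes in a 7-exo-trig sense at the carbonyl carbon, the chair sharing its C(carbonyl)–C(gamma)–C(beta) edge with the new ring, so that the transition state resembles a bridged bicyclo[4.3.1]decane. The C8/C9 relative configuration follows from the alkene geometry, because the four-atom tether can span the chair only if the aryl group is pseudo-axial, the methyl group cis to CH2B is axial as well and anti to it, and this places methyl and hydroxyl cis on the new ring. The absolute configuration is chosen by the phosphoric acid, which has to tell apart the two mirror-image chairs of an achiral substrate. The step therefore needs one aldehyde face and the cis diastereomer; the second is secured by the defined E alkene together with the short tether, which excludes the equatorial-aryl chair and the boat, whereas the first rests on the catalyst alone.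

Step 12
Reactants: 18 (8S,9S)-9-hydroxy-2,3,3',4,5'-pentamethoxy-8-methyl-7-methylidene-6,7,8,9-tetrahydrospiro[benzo[7]annulene-5,1'-cyclohexa[2,5]dien]-4'-one
Product: 19 (7R,8S,9S)-9-hydroxy-2,3,3',4,5'-pentamethoxy-7,8-dimethyl-6,7,8,9-tetrahydrospiro[benzo[7]annulene-5,1'-cyclohexa[2,5]dien]-4'-one
Conditions: [Ir(cod)(PCy3)(py)]PF6 (5 mol%), H2 (1 atm), CH2Cl2, 0 °C to rt
Reagents that add atoms: none
Why: In this hydroxyl-directed hydrogenation the cationic iridium centre binds the homoallylic hydroxyl and delivers hydrogen to the 1,1-disubstituted alkene from the hydroxyl face, so that the new C7 methyl is trans to the hydroxyl and to the C8 methyl, while the hindered methoxy-enone double bonds are left alone.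

Step 13
Reactants: 19 (7R,8S,9S)-9-hydroxy-2,3,3',4,5'-pentamethoxy-7,8-dimethyl-6,7,8,9-tetrahydrospiro[benzo[7]annulene-5,1'-cyclohexa[2,5]dien]-4'-one; 20 benzoic acid
Product: 21 (7R,8S,9R)-2,3,3',4,5'-pentamethoxy-7,8-dimethyl-4'-oxo-6,7,8,9-tetrahydrospiro[benzo[7]annulene-5,1'-cyclohexa[2,5]dien]-9-yl benzoate
Conditions: PPh3, DIAD, THF, 0 °C to rt
Reagents that add atoms: none
Why: In the Mitsunobu reaction the alkoxyphosphonium ion of the benzylic alcohol is displaced by benzoate with inversion at C9 under neutral conditions that spare the acid-labile spirodienone, and attack anti to the C8 methyl leads to the same trans ester even if the displacement has some ionic character.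

**Compound list**

1 | 2-bromo-3,4,5-trimethoxybenzaldehyde | COc1cc(C=O)c(Br)c(OC)c1OC | starting material
2 | 3,5-dimethoxyphenylboronic acid | COc1cc(OC)cc(c1)B(O)O | starting material
3 | 2-(3,5-dimethoxyphenyl)-3,4,5-trimethoxybenzaldehyde | COc1cc(OC)cc(c1)-c1c(C=O)cc(OC)c(OC)c1OC | intermediate
4 | [2-(3,5-dimethoxyphenyl)-3,4,5-trimethoxyphenyl]methanol | COc1cc(OC)cc(c1)-c1c(CO)cc(OC)c(OC)c1OC | intermediate
5 | (E)-but-2-enal (crotonaldehyde) | C/C=C/C=O | starting material
6 | (2R*,3S*)-2,3-dibromobutanal, racemic, one enantiomer drawn | C[C@H](Br)[C@H](Br)C=O | intermediate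
7 | (Z)-2-bromobut-2-enal | C/C=C(\Br)C=O | intermediate
8 | (Z)-2-bromobut-2-en-1-ol | C/C=C(\Br)CO | intermediate
9 | (Z)-1,2-dibromobut-2-ene | C/C=C(\Br)CBr | intermediate
10 | dilithium salt of 4 after two-electron reduction: lithium benzylic alkoxide bearing the 1-aryl-3,5-dimethoxycyclohexa-2,5-dien-1-ide | [Li+].[Li+].[O-]Cc1cc(OC)c(OC)c(OC)c1[C-]1C=C(OC)CC(OC)=C1 | intermediate
11 | {2-[1-((Z)-2-bromobut-2-en-1-yl)-3,5-dimethoxycyclohexa-2,5-dien-1-yl]-3,4,5-trimethoxyphenyl}methanol | COC1=CC(C=C(OC)C1)(C/C(Br)=C/C)c1c(CO)cc(OC)c(OC)c1OC | intermediate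
12 | 2-[1-((Z)-2-bromobut-2-en-1-yl)-3,5-dimethoxy-4-oxocyclohexa-2,5-dien-1-yl]-3,4,5-trimethoxybenzaldehyde | COC1=CC(C=C(OC)C1=O)(C/C(Br)=C/C)c1c(C=O)cc(OC)c(OC)c1OC | intermediate
13 | 4-((Z)-2-bromobut-2-en-1-yl)-4-[6-(dimethoxymethyl)-2,3,4-trimethoxyphenyl]-2,6-dimethoxycyclohexa-2,5-dien-1-one | COC1=CC(C=C(OC)C1=O)(C/C(Br)=C/C)c1c(C(OC)OC)cc(OC)c(OC)c1OC | intermediate
14 | bis(4,4,5,5-tetramethyl-1,3,2-dioxaborolan-2-yl)methane | CC1(C)OB(CB2OC(C)(C)C(C)(C)O2)OC1(C)C | starting material
15 | 4-[6-(dimethoxymethyl)-2,3,4-trimethoxyphenyl]-2,6-dimethoxy-4-{(E)-2-[(4,4,5,5-tetramethyl-1,3,2-dioxaborolan-2-yl)methyl]but-2-en-1-yl}cyclohexa-2,5-dien-1-one | COC1=CC(C=C(OC)C1=O)(C/C(CB2OC(C)(C)C(C)(C)O2)=C/C)c1c(C(OC)OC)cc(OC)c(OC)c1OC | intermediate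
16 | 2-(3,5-dimethoxy-4-oxo-1-{(E)-2-[(4,4,5,5-tetramethyl-1,3,2-dioxaborolan-2-yl)methyl]but-2-en-1-yl}cyclohexa-2,5-dien-1-yl)-3,4,5-trimethoxybenzaldehyde | COC1=CC(C=C(OC)C1=O)(C/C(CB2OC(C)(C)C(C)(C)O2)=C/C)c1c(C=O)cc(OC)c(OC)c1OC | intermediate
17 | O-(4,4,5,5-tetramethyl-1,3,2-dioxaborolan-2-yl) ether of 18 | COC1=CC2(C=C(OC)C1=O)CC(=C)[C@H](C)[C@H](OB3OC(C)(C)C(C)(C)O3)c1cc(OC)c(OC)c(OC)c12 | intermediate
18 | (8S,9S)-9-hydroxy-2,3,3',4,5'-pentamethoxy-8-methyl-7-methylidene-6,7,8,9-tetrahydrospiro[benzo[7]annulene-5,1'-cyclohexa[2,5]dien]-4'-one | COC1=CC2(C=C(OC)C1=O)CC(=C)[C@H](C)[C@H](O)c1cc(OC)c(OC)c(OC)c12 | intermediate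
19 | (7R,8S,9S)-9-hydroxy-2,3,3',4,5'-pentamethoxy-7,8-dimethyl-6,7,8,9-tetrahydrospiro[benzo[7]annulene-5,1'-cyclohexa[2,5]dien]-4'-one | COC1=CC2(C=C(OC)C1=O)C[C@@H](C)[C@H](C)[C@H](O)c1cc(OC)c(OC)c(OC)c12 | intermediate
20 | benzoic acid | OC(=O)c1ccccc1 | starting material
21 | (7R,8S,9R)-2,3,3',4,5'-pentamethoxy-7,8-dimethyl-4'-oxo-6,7,8,9-tetrahydrospiro[benzo[7]annulene-5,1'-cyclohexa[2,5]dien]-9-yl benzoate (CNP0201356.1) | COC1=CC2(C=C(OC)C1=O)C[C@@H](C)[C@H](C)[C@@H](OC(=O)c1ccccc1)c1cc(OC)c(OC)c(OC)c12 | target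

**Step count**

Total step count: 13.
Longest linear sequence: 11 steps (from 5 through steps 3, 4, 5, 6, 7, 8, 9, 10, 11, 12 and 13); from 1 the sequence is 10 steps.

**Steps most likely to fail**

Step 11. The enantioface discrimination may be weak or inverted, because the tether forces the aryl group into the pseudo-axial site that the catalyst normally finds occupied by hydrogen, and a racemic background closure may begin while the aldehyde is being unmasked. Fallback (classical resolution in place of catalyst control): setting out from 16, the ring is closed without catalyst in toluene at 40 °C, which through the same chair should give the racemic cis alcohol F1. Esterification with (S)-2-methoxy-2-phenylacetic acid (DCC, DMAP, CH2Cl2) should give two diastereomers, the (8S,9S) ester F2 and the (8R,9R) ester F3, to be separated by chromatography. Methanolysis of F2 (K2CO3, MeOH, 0 °C) brings the route back at 18.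

Step 6. C-alkylation of the ring-junction carbanion may be too slow next to the doubly ortho-substituted ring A, so that protonation, loss of HBr from the bromoalkene or loss of a methoxy group from ring A takes over. Fallback (the quaternary carbon is built before ring A carries its ortho substituent): setting out from 2, Suzuki–Miyaura coupling with 5-bromo-1,2,3-trimethoxybenzene should give 3,3',4,5,5'-pentamethoxybiphenyl F4. Birch reductive alkylation with 9 under the conditions of step 6, now at an unhindered carbanion, should give the bromoalkenyl cyclohexadiene F5, and oxidation under the conditions of step 7 the 4-aryl-4-alkyl dienone F6. Rieche formylation (Cl2CHOMe, AgOSO2CF3, CH2Cl2, −78 °C) at one of the two equivalent ring A positions ortho to the quaternary carbon brings the route back at 12.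

Step 7. The two enol ethers may be hydrolysed or over-oxidised, or the peroxyl radical may attack the allylic positions of the arm, before the doubly allylic methylene is converted. Fallback (the central carbonyl is introduced at the 1,3-dione stage instead of by C–H oxidation of the diene): setting out from 11, MnO2 in CH2Cl2 should oxidise only the benzylic alcohol and give the diene aldehyde F7. Aqueous oxalic acid in THF should hydrolyse both enol ethers to the cyclohexane-1,3-dione F8. Riley oxidation with SeO2 (dioxane/H2O) converts the doubly activated methylene into the central carbonyl, the vicinal tricarbonyl being expected as its bis-enol, the 2,6-dihydroxy dienone F9. O-Methylation of both enols (Me2SO4, K2CO3, acetone) brings the route back at 12.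

**Further compounds**

F1 | step 11 | racemic (8S*,9S*)-9-hydroxy-2,3,3',4,5'-pentamethoxy-8-methyl-7-methylidene-6,7,8,9-tetrahydrospiro[benzo[7]annulene-5,1'-cyclohexa[2,5]dien]-4'-one (18 and its enantiomer) | COC1=CC2(C=C(OC)C1=O)CC(=C)[C@H](C)[C@H](O)c1cc(OC)c(OC)c(OC)c12.COC1=CC2(C=C(OC)C1=O)CC(=C)[C@@H](C)[C@@H](O)c1cc(OC)c(OC)c(OC)c12
F2 | step 11 | (8S,9S)-2,3,3',4,5'-pentamethoxy-8-methyl-7-methylidene-4'-oxo-6,7,8,9-tetrahydrospiro[benzo[7]annulene-5,1'-cyclohexa[2,5]dien]-9-yl (S)-2-methoxy-2-phenylacetate | COC1=CC2(C=C(OC)C1=O)CC(=C)[C@H](C)[C@H](OC(=O)[C@@H](OC)c1ccccc1)c1cc(OC)c(OC)c(OC)c12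
F3 | step 11 | (8R,9R)-2,3,3',4,5'-pentamethoxy-8-methyl-7-methylidene-4'-oxo-6,7,8,9-tetrahydrospiro[benzo[7]annulene-5,1'-cyclohexa[2,5]dien]-9-yl (S)-2-methoxy-2-phenylacetate | COC1=CC2(C=C(OC)C1=O)CC(=C)[C@@H](C)[C@@H](OC(=O)[C@@H](OC)c1ccccc1)c1cc(OC)c(OC)c(OC)c12
F4 | step 6 | 3,3',4,5,5'-pentamethoxy-1,1'-biphenyl | COc1cc(OC)cc(c1)-c1cc(OC)c(OC)c(OC)c1
F5 | step 6 | 5-[1-((Z)-2-bromobut-2-en-1-yl)-3,5-dimethoxycyclohexa-2,5-dien-1-yl]-1,2,3-trimethoxybenzene | COC1=CC(C=C(OC)C1)(C/C(Br)=C/C)c1cc(OC)c(OC)c(OC)c1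
F6 | step 6 | 4-((Z)-2-bromobut-2-en-1-yl)-2,6-dimethoxy-4-(3,4,5-trimethoxyphenyl)cyclohexa-2,5-dien-1-one | COC1=CC(C=C(OC)C1=O)(C/C(Br)=C/C)c1cc(OC)c(OC)c(OC)c1
F7 | step 7 | 2-[1-((Z)-2-bromobut-2-en-1-yl)-3,5-dimethoxycyclohexa-2,5-dien-1-yl]-3,4,5-trimethoxybenzaldehyde | COC1=CC(C=C(OC)C1)(C/C(Br)=C/C)c1c(C=O)cc(OC)c(OC)c1OC
F8 | step 7 | 2-[1-((Z)-2-bromobut-2-en-1-yl)-3,5-dioxocyclohexyl]-3,4,5-trimethoxybenzaldehyde | O=C1CC(=O)CC(C1)(C/C(Br)=C/C)c1c(C=O)cc(OC)c(OC)c1OC
F9 | step 7 | 2-[1-((Z)-2-bromobut-2-en-1-yl)-3,5-dihydroxy-4-oxocyclohexa-2,5-dien-1-yl]-3,4,5-trimethoxybenzaldehyde | OC1=CC(C=C(O)C1=O)(C/C(Br)=C/C)c1c(C=O)cc(OC)c(OC)c1OC
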